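Everything rests on cutting the two upper interflavan bonds, C4(U)–C8(G) and C4(G)–C8(M), so that the epigallocatechin gallate unit G acts as a linchpin. The key step exploits the galloyl ester on O3 of ring C of unit G: standing next to C4, it keeps that carbon latent while C8 of ring A captures the C4 cation of bromine-capped unit U, and it then bridges the C4 cation of G to steer attack by C8 of the epicatechin–catechin dimer. One flask forms both bonds and both new C4 stereocentres. The precursors are benzyl-protected: an 8-bromo-4-alkoxy epicatechin, a 4-arylthio epigallocatechin gallate and the 4β→8 dimer.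

Key step: step 11

Remark on the structures: read atom by atom, the target is epicatechin-(4β→8)-epigallocatechin 3-O-gallate-(4β→8)-epicatechin-(4β→8)-catechin, every unit 2R and every interflavan bond 3,4-trans; the building blocks drawn below agree with it.

Remark on the precursor design: an oxygen leaving group at C4 of unit G would not be safely latent, because 3-O-acyl-4-alkoxyflavans are themselves ordinary electrophiles for Me3SiOTf at −78 °C (a trans ester may even assist ionisation), and the C8 bromine on ring A of unit U slows that unit's own ionisation. C4 of unit G therefore carries a 2,6-dimethylphenylthio group, which a silyl Lewis acid leaves alone and a thiophile releases on demand; the hindered aryl group keeps sulfur from intercepting the first cation.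

Remark on unit G: it is assembled from (−)-epigallocatechin and 3,4,5-tris(benzyloxy)benzoic acid, both taken as commercial. This way the ester never meets carbonate and phenoxides, and the DDQ oxidation runs on a free 3-ol.

Step 1
Reactants: 1 (−)-epicatechin
Product: 2 5,7,3',4'-tetra-O-benzyl-(−)-epicatechin
Conditions: BnBr, K2CO3, DMF, 0 °C → rt, argon
Reagents that add atoms: benzyl bromide, BrCc1ccccc1
Why: Williamson ether synthesis in which K2CO3 deprotonates only the four phenols, so the C3 alcohol and both stereocentres should stay untouched.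

Step 2
Reactants: 2 5,7,3',4'-tetra-O-benzyl-(−)-epicatechin
Product: 3 8-bromo-5,7,3',4'-tetra-O-benzyl-(−)-epicatechin
Conditions: NBS (1.0 equiv), CH2Cl2, −78 °C → rt
Reagents that add atoms: N-bromosuccinimide, O=C1CCC(=O)N1Br
Why: Electrophilic aromatic bromination, for which ring A is the most electron-rich arene and C8 (between O1 and the C7 ether) its most accessible position, so one equivalent should brominate there only.

Step 3
Reactants: 3 8-bromo-5,7,3',4'-tetra-O-benzyl-(−)-epicatechin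
Product: 4 8-bromo-4β-(2-ethoxyethoxy)-5,7,3',4'-tetra-O-benzylepicatechin (unit U)
Conditions: DDQ, EtOCH2CH2OH, CH2Cl2, rt
Reagents that add atoms: 2-ethoxyethanol, CCOCCO
Why: DDQ benzylic oxidation in which hydride abstraction at C4 gives a cation stabilised by the oxygenated ring A and the alcohol adds to the β face, anti to the α-oriented C3 hydroxyl and C2 aryl, setting C4 trans to O3.

Step 4
Reactants: 2 5,7,3',4'-tetra-O-benzyl-(−)-epicatechin
Product: 5 4β-(2-ethoxyethoxy)-5,7,3',4'-tetra-O-benzylepicatechin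
Conditions: DDQ, EtOCH2CH2OH, CH2Cl2, rt
Reagents that add atoms: 2-ethoxyethanol, CCOCCO
Why: The same DDQ benzylic oxidation on the unbrominated ether, with alcohol capture of the C4 cation anti to the C3 hydroxyl and C2 aryl setting the 4β (3,4-trans) acetal.

Step 5
Reactants: 6 (+)-catechin
Product: 7 5,7,3',4'-tetra-O-benzyl-(+)-catechin
Conditions: BnBr, K2CO3, DMF, 0 °C → rt, argon
Reagents that add atoms: benzyl bromide, BrCc1ccccc1
Why: Williamson ether synthesis selective for the four phenols under carbonate, leaving the C3 alcohol and the 2R,3S centres unchanged.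

Step 6
Reactants: 5 4β-(2-ethoxyethoxy)-5,7,3',4'-tetra-O-benzylepicatechin; 7 5,7,3',4'-tetra-O-benzyl-(+)-catechin
Product: 8 octa-O-benzyl epicatechin-(4β→8)-catechin (M–T dimer, both C3 hydroxyls free)
Conditions: Me3SiOTf (cat.), 7 (3 equiv), CH2Cl2, −78 °C; Et3N quench
Reagents that add atoms: none
Why: Lewis-acid-promoted Friedel–Crafts condensation of a 4-alkoxyflavan-3-ol with a C8 nucleophile, in which C8 of 7 attacks the C4 cation of 5 on the β face, anti to the C3 hydroxyl and C2 aryl (C4 of unit M trans to O3), while the recoverable excess of 7 outcompetes C8 of 5 itself.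

Step 7
Reactants: 9 (−)-epigallocatechin
Product: 10 5,7,3',4',5'-penta-O-benzyl-(−)-epigallocatechin
Conditions: BnBr, K2CO3, DMF, 0 °C → rt, argon
Reagents that add atoms: benzyl bromide, BrCc1ccccc1
Why: Williamson ether synthesis of the five phenols under carbonate in degassed solvent, which protects the oxidation-prone pyrogallol ring B while the C3 alcohol and the 2R,3R centres should stay untouched.

Step 8
Reactants: 10 5,7,3',4',5'-penta-O-benzyl-(−)-epigallocatechin
Product: 11 4β-(2-ethoxyethoxy)-5,7,3',4',5'-penta-O-benzylepigallocatechin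
Conditions: DDQ, EtOCH2CH2OH, CH2Cl2, rt
Reagents that add atoms: 2-ethoxyethanol, CCOCCO
Why: DDQ benzylic oxidation at C4, whose hydrogens are the only benzylic ones conjugated to the trioxygenated ring A, followed by alcohol capture anti to the α-oriented C3 hydroxyl and C2 aryl to set the 4β (3,4-trans) acetal.

Step 9
Reactants: 11 4β-(2-ethoxyethoxy)-5,7,3',4',5'-penta-O-benzylepigallocatechin; 12 3,4,5-tris(benzyloxy)benzoic acid
Product: 13 4β-(2-ethoxyethoxy)-octa-O-benzyl-epigallocatechin 3-O-gallate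
Conditions: DCC, DMAP (cat.), CH2Cl2, 0 °C → rt
Reagents that add atoms: none
Why: Steglich esterification of the C3 alcohol through the O-acylisourea and the acylpyridinium ion, under neutral conditions that should spare the C4 acetal and leave C3 unchanged because its C–O bond is not broken.

Step 10
Reactants: 13 4β-(2-ethoxyethoxy)-octa-O-benzyl-epigallocatechin 3-O-gallate
Product: 14 4β-(2,6-dimethylphenylthio)-octa-O-benzyl-epigallocatechin 3-O-gallate (unit G)
Conditions: 2,6-Me2C6H3SH (5 equiv), Me3SiOTf (cat.), CH2Cl2, −40 → 0 °C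
Reagents that add atoms: 2,6-dimethylbenzenethiol, Cc1cccc(C)c1S
Why: Lewis-acid-catalysed acetal-to-thioether exchange (thiolysis of a 4-alkoxyflavan), in which the excess thiol captures the gallate-bridged C4 cation on the β face faster than C8 of a second molecule can, giving the 3,4-trans sulfide.

Step 11
Reactants: 4 8-bromo-4β-(2-ethoxyethoxy)-5,7,3',4'-tetra-O-benzylepicatechin (unit U); 14 4β-(2,6-dimethylphenylthio)-octa-O-benzyl-epigallocatechin 3-O-gallate (unit G); 8 octa-O-benzyl epicatechin-(4β→8)-catechin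
Product: 16 eicosa-O-benzyl 8-bromoepicatechin-(4β→8)-epigallocatechin 3-O-gallate-(4β→8)-epicatechin-(4β→8)-catechin, via bromo thio dimer 15 (not isolated)
Conditions: 4 (1.0 equiv), 14 (1.0 equiv), Me3SiOTf (0.2 equiv), 4 Å MS, CH2Cl2, −78 → −40 °C; then 8 (1.2 equiv), Me2S(SMe)BF4 (1.5 equiv), −78 → 0 °C; Et3N quench
Reagents that add atoms: none
Why: Proposed new method: Me3SiOTf activates the 2-ethoxyethoxy group of 4 and releases a C4 cation stabilised by the O1/O5/O7-substituted ring A, which C8 of ring A of 14 captures in a Friedel–Crafts alkylation to give 15, the C4–S bond of 14 (also flanked by the O3 galloyl ester) being inert to the hard silyl Lewis acid; Me2S(SMe)BF4 then sulfenylates that sulfur, the gallate carbonyl helps expel the disulfide as a C3/C4-bridged acyloxonium ion, and C8 of the upper ring A of 8 attacks C4. The closest known reaction types are the Me3SiOTf-promoted condensation of 4-alkoxyflavan-3-ol benzyl ethers with C8 nucleophiles and the thiophile-promoted condensation of 4-thioflavans, joined here in the one-flask order used for imidate-then-thioglycoside oligosaccharide assembly, which has not been shown on a flavan carrying an ester at O3. No ring is closed. C4 of unit U is set by attack on the β face, anti to the α-oriented C3 hydroxyl and C2 aryl groups, and C4 of unit G by attack anti to the α-face gallate bridge, so both new bonds are 3,4-trans. The step needs ordered ionisation, secured by the oxygen versus sulfur leaving groups and the ester at O3; C8 over C6 attack, innate to the 5,7-dibenzyloxy ring A; and no self-condensation, secured by the C8 bromine of 4 and the lack of any free C8 in 15 and 16.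

Step 12
Reactants: 16 eicosa-O-benzyl 8-bromo tetramer
Product: 17 epicatechin-(4β→8)-epigallocatechin 3-O-gallate-(4β→8)-epicatechin-(4β→8)-catechin (CNP0332815.1)
Conditions: H2 (1 atm), Pd(OH)2/C, Et3N (2 equiv), THF/MeOH/H2O, rt
Reagents that add atoms: none
Why: Catalytic hydrogenolysis, in which Pd(OH)2 on carbon should cleave all twenty benzyl ethers and the aryl C–Br bond while Et3N neutralises the HBr that could otherwise cleave the acid-labile interflavan bonds, leaving the gallate ester and every stereocentre untouched.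

Compound list
1 | (−)-epicatechin, (2R,3R)-flavan-3,5,7,3',4'-pentol | O[C@@H]1Cc2c(O)cc(O)cc2O[C@@H]1c1ccc(O)c(O)c1 | starting material
2 | 5,7,3',4'-tetra-O-benzyl-(−)-epicatechin (2R,3R; C3 hydroxyl free) | O[C@@H]1Cc2c(OCc9ccccc9)cc(OCc9ccccc9)cc2O[C@@H]1c1ccc(OCc9ccccc9)c(OCc9ccccc9)c1 | intermediate
3 | 8-bromo-5,7,3',4'-tetra-O-benzyl-(−)-epicatechin | O[C@@H]1Cc2c(OCc9ccccc9)cc(OCc9ccccc9)c(Br)c2O[C@@H]1c1ccc(OCc9ccccc9)c(OCc9ccccc9)c1 | intermediate
4 | 8-bromo-4β-(2-ethoxyethoxy)-5,7,3',4'-tetra-O-benzylepicatechin (unit U; 2,3-cis, 3,4-trans, C3 hydroxyl free) | CCOCCO[C@H]1c2c(OCc9ccccc9)cc(OCc9ccccc9)c(Br)c2O[C@H](c2ccc(OCc9ccccc9)c(OCc9ccccc9)c2)[C@@H]1O | intermediate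
5 | 4β-(2-ethoxyethoxy)-5,7,3',4'-tetra-O-benzylepicatechin (2,3-cis, 3,4-trans) | CCOCCO[C@H]1c2c(OCc9ccccc9)cc(OCc9ccccc9)cc2O[C@H](c2ccc(OCc9ccccc9)c(OCc9ccccc9)c2)[C@@H]1O | intermediate
6 | (+)-catechin, (2R,3S)-flavan-3,5,7,3',4'-pentol | O[C@H]1Cc2c(O)cc(O)cc2O[C@@H]1c1ccc(O)c(O)c1 | starting material
7 | 5,7,3',4'-tetra-O-benzyl-(+)-catechin (2R,3S; C3 hydroxyl free) | O[C@H]1Cc2c(OCc9ccccc9)cc(OCc9ccccc9)cc2O[C@@H]1c1ccc(OCc9ccccc9)c(OCc9ccccc9)c1 | intermediate
8 | octa-O-benzyl epicatechin-(4β→8)-catechin (M–T dimer; C8 of the epicatechin unit free) | c1c(OCc9ccccc9)cc(OCc9ccccc9)c2c1O[C@H](c1ccc(OCc9ccccc9)c(OCc9ccccc9)c1)[C@H](O)[C@H]2c1c(OCc9ccccc9)cc(OCc9ccccc9)c2c1O[C@H](c1ccc(OCc9ccccc9)c(OCc9ccccc9)c1)[C@@H](O)C2 | intermediate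
9 | (−)-epigallocatechin, (2R,3R)-flavan-3,5,7,3',4',5'-hexol | O[C@@H]1Cc2c(O)cc(O)cc2O[C@@H]1c1cc(O)c(O)c(O)c1 | starting material
10 | 5,7,3',4',5'-penta-O-benzyl-(−)-epigallocatechin (2R,3R; C3 hydroxyl free) | O[C@@H]1Cc2c(OCc9ccccc9)cc(OCc9ccccc9)cc2O[C@@H]1c1cc(OCc9ccccc9)c(OCc9ccccc9)c(OCc9ccccc9)c1 | intermediate
11 | 4β-(2-ethoxyethoxy)-5,7,3',4',5'-penta-O-benzylepigallocatechin (2,3-cis, 3,4-trans, C3 hydroxyl free) | CCOCCO[C@H]1c2c(OCc9ccccc9)cc(OCc9ccccc9)cc2O[C@H](c2cc(OCc9ccccc9)c(OCc9ccccc9)c(OCc9ccccc9)c2)[C@@H]1O | intermediate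
12 | 3,4,5-tris(benzyloxy)benzoic acid | O=C(O)c1cc(OCc2ccccc2)c(OCc2ccccc2)c(OCc2ccccc2)c1 | starting material
13 | 4β-(2-ethoxyethoxy)-octa-O-benzyl-epigallocatechin 3-O-gallate (2,3-cis, 3,4-trans) | O=C(O[C@@H]1[C@@H](OCCOCC)c2c(OCc9ccccc9)cc(OCc9ccccc9)cc2O[C@@H]1c1cc(OCc9ccccc9)c(OCc9ccccc9)c(OCc9ccccc9)c1)c1cc(OCc9ccccc9)c(OCc9ccccc9)c(OCc9ccccc9)c1 | intermediate
14 | 4β-(2,6-dimethylphenylthio)-octa-O-benzyl-epigallocatechin 3-O-gallate (unit G; 2,3-cis, 3,4-trans) | O=C(O[C@@H]1[C@@H](Sc3c(C)cccc3C)c2c(OCc9ccccc9)cc(OCc9ccccc9)cc2O[C@@H]1c1cc(OCc9ccccc9)c(OCc9ccccc9)c(OCc9ccccc9)c1)c1cc(OCc9ccccc9)c(OCc9ccccc9)c(OCc9ccccc9)c1 | intermediate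
15 | dodeca-O-benzyl 8-bromoepicatechin-(4β→8)-[4β-(2,6-dimethylphenylthio)epigallocatechin 3-O-gallate] (formed in the flask) | O=C(O[C@@H]1[C@@H](Sc3c(C)cccc3C)c2c(OCc9ccccc9)cc(OCc9ccccc9)c([C@H]3c4c(OCc9ccccc9)cc(OCc9ccccc9)c(Br)c4O[C@H](c4ccc(OCc9ccccc9)c(OCc9ccccc9)c4)[C@@H]3O)c2O[C@@H]1c1cc(OCc9ccccc9)c(OCc9ccccc9)c(OCc9ccccc9)c1)c1cc(OCc9ccccc9)c(OCc9ccccc9)c(OCc9ccccc9)c1 | intermediate
16 | eicosa-O-benzyl 8-bromoepicatechin-(4β→8)-epigallocatechin 3-O-gallate-(4β→8)-epicatechin-(4β→8)-catechin | O=C(O[C@@H]1[C@@H](c2c(OCc9ccccc9)cc(OCc9ccccc9)c3c2O[C@H](c2ccc(OCc9ccccc9)c(OCc9ccccc9)c2)[C@H](O)[C@H]3c2c(OCc9ccccc9)cc(OCc9ccccc9)c3c2O[C@H](c2ccc(OCc9ccccc9)c(OCc9ccccc9)c2)[C@@H](O)C3)c2c(OCc9ccccc9)cc(OCc9ccccc9)c([C@H]3c4c(OCc9ccccc9)cc(OCc9ccccc9)c(Br)c4O[C@H](c4ccc(OCc9ccccc9)c(OCc9ccccc9)c4)[C@@H]3O)c2O[C@@H]1c1cc(OCc9ccccc9)c(OCc9ccccc9)c(OCc9ccccc9)c1)c1cc(OCc9ccccc9)c(OCc9ccccc9)c(OCc9ccccc9)c1 | intermediate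
17 | epicatechin-(4β→8)-epigallocatechin 3-O-gallate-(4β→8)-epicatechin-(4β→8)-catechin (CNP0332815.1) | O=C(O[C@@H]1[C@@H](c2c(O)cc(O)c3c2O[C@H](c2ccc(O)c(O)c2)[C@H](O)[C@H]3c2c(O)cc(O)c3c2O[C@H](c2ccc(O)c(O)c2)[C@@H](O)C3)c2c(O)cc(O)c([C@H]3c4c(O)cc(O)cc4O[C@H](c4ccc(O)c(O)c4)[C@@H]3O)c2O[C@@H]1c1cc(O)c(O)c(O)c1)c1cc(O)c(O)c(O)c1 | target

Total step count: 12. Longest linear sequence: 6 steps (9 → 10 → 11 → 13 → 14 → 16 → 17).

Steps most likely to fail

1. Step 11 (bears the label). The programmed order may break down: sulfur transfer between units in the first stage, sulfenylation of the free C8 of the dimer by the thiophile, or recapture of the second cation by liberated 2-ethoxyethanol could leave the flask at mixed oligomers. The fallback uses known chemistry only, a bottom-up chain extension by two separate Me3SiOTf condensations, each with one electrophile and one C8 nucleophile. It sets out from 13 and 8: slow addition of 13 to 8 (2.5 equiv, excess recovered) and Me3SiOTf in CH2Cl2 at −78 → −30 °C should give hexadeca-O-benzyl epigallocatechin 3-O-gallate-(4β→8)-epicatechin-(4β→8)-catechin F1, whose only free C8 is on unit G and whose new bond is set trans by the gallate bridge. Equimolar condensation of F1 with the capped electrophile 4 (Me3SiOTf, CH2Cl2, −78 °C) comes back to the route at 16.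

2. Step 10. Ionisation of the ester-flanked acetal may be sluggish, so that the conditions needed for exchange also allow self-condensation through the free C8 or migration of the ester. The fallback forms the C–S bond before the ester is in place, on the more easily ionised 3-ol. It sets out from 11: thiolysis with 2,6-dimethylbenzenethiol (5 equiv) and BF3·OEt2 in CH2Cl2 at −78 → −30 °C should give 4β-(2,6-dimethylphenylthio)-5,7,3',4',5'-penta-O-benzylepigallocatechin F2, with its C3 hydroxyl free; Steglich esterification with acid 12 (DCC, DMAP cat., CH2Cl2) comes back to the route at 14.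

3. Step 12. Cleavage of twenty benzyl ethers may stop short through poisoning of the catalyst by bromide, and the amine-containing medium may promote oxidation of the free polyphenol on work-up. The fallback separates the two tasks. It sets out from 16: radical hydrodebromination (Bu3SnH, AIBN, toluene, 80 °C) should give the bromine-free eicosa-O-benzyl epicatechin-(4β→8)-epigallocatechin 3-O-gallate-(4β→8)-epicatechin-(4β→8)-catechin F3, and amine-free hydrogenolysis (H2, Pd(OH)2/C, THF/MeOH/H2O, rt) comes back to the route at 17.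

Further compounds
F1 | step 11 | hexadeca-O-benzyl epigallocatechin 3-O-gallate-(4β→8)-epicatechin-(4β→8)-catechin | O=C(O[C@@H]1[C@@H](c2c(OCc9ccccc9)cc(OCc9ccccc9)c3c2O[C@H](c2ccc(OCc9ccccc9)c(OCc9ccccc9)c2)[C@H](O)[C@H]3c2c(OCc9ccccc9)cc(OCc9ccccc9)c3c2O[C@H](c2ccc(OCc9ccccc9)c(OCc9ccccc9)c2)[C@@H](O)C3)c2c(OCc9ccccc9)cc(OCc9ccccc9)cc2O[C@@H]1c1cc(OCc9ccccc9)c(OCc9ccccc9)c(OCc9ccccc9)c1)c1cc(OCc9ccccc9)c(OCc9ccccc9)c(OCc9ccccc9)c1
F2 | step 10 | 4β-(2,6-dimethylphenylthio)-5,7,3',4',5'-penta-O-benzylepigallocatechin (2,3-cis, 3,4-trans, C3 hydroxyl free) | Cc1cccc(C)c1S[C@H]1c2c(OCc9ccccc9)cc(OCc9ccccc9)cc2O[C@H](c2cc(OCc9ccccc9)c(OCc9ccccc9)c(OCc9ccccc9)c2)[C@@H]1O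
F3 | step 12 | eicosa-O-benzyl epicatechin-(4β→8)-epigallocatechin 3-O-gallate-(4β→8)-epicatechin-(4β→8)-catechin (no bromine) | O=C(O[C@@H]1[C@@H](c2c(OCc9ccccc9)cc(OCc9ccccc9)c3c2O[C@H](c2ccc(OCc9ccccc9)c(OCc9ccccc9)c2)[C@H](O)[C@H]3c2c(OCc9ccccc9)cc(OCc9ccccc9)c3c2O[C@H](c2ccc(OCc9ccccc9)c(OCc9ccccc9)c2)[C@@H](O)C3)c2c(OCc9ccccc9)cc(OCc9ccccc9)c([C@H]3c4c(OCc9ccccc9)cc(OCc9ccccc9)cc4O[C@H](c4ccc(OCc9ccccc9)c(OCc9ccccc9)c4)[C@@H]3O)c2O[C@@H]1c1cc(OCc9ccccc9)c(OCc9ccccc9)c(OCc9ccccc9)c1)c1cc(OCc9ccccc9)c(OCc9ccccc9)c(OCc9ccccc9)c1
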